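Precatalyst, catalyst and idle complex together hold the catalyst charge, and at a given conversion the rate goes with the part of it standing as catalyst.

| flask | left-handed substrate | right-handed substrate | reagent | precatalyst | added ligand | remark |
|---|---|---|---|---|---|---|
| maple | 0.018 M | 0.018 M | 0.0104 M | 9.5 µM | 39 µM | run made earlier |
| oak | 0.029 M | 0.029 M | 0.0104 M | 9.5 µM | 39 µM | run made earlier |
| larch | 0.013 M | 0.013 M | 0.0104 M | 14 µM | 39 µM | run made earlier |
| flask | 0.013 M | 0.013 M | 0.0104 M | 9.5 µM | 39 µM |  |

- maple (time / h: left-handed product / %): 2.00: 0; 6.00: 11; 10.0: 13; 15.0: 19
- oak (time / h: left-handed product / %): 1.33: 0; 3.00: 2; 6.00: 10; 15.0: 14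
- larch (time / h: left-handed product / %): 2.00: 7; 6.00: 15; 10.0: 18; 15.0: 25

(readings scatter by 2 percentage points)

* factor on the rate of making left-handed product when 5.0% of the left-handed substrate and right-handed substrate together are converted if precatalyst is charged twice over
* factor on the rate when 5.0% of the left-handed substrate and right-handed substrate together are converted if precatalyst is charged at 50 µM instead

1. The main step by itself: with the catalyst working from the start, the rate at 5.0% conversion scales with the load. Doubling gives 2, and 50 µM gives 5.26.

2. Adding release: maple reads 0% at 2.00 h but 11% at 6.00 h, which this reckoning takes as a slow appearance of catalyst. While catalyst grows in proportion to time, conversion grows as load times time squared. Equal conversion therefore comes earlier by the root of the load, and the rate then scales with that root, an exponent of 0.500.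

3. The correction: release bends as precatalyst is used. Let u be the time to 5.0% divided by the release time; the next order adds u divided by 6. This reckoning takes a guess of 0.500 for u. That gives 0.583, the load exponent, the power of the precatalyst charge that the rate at equal conversion follows. The factors become 1.50 and 2.63.

4. The rest: at equal conversion, substrates and reagent stand about equal in the compared flasks, so they cancel. Added ligand also forms idle complex; maple, oak and larch each carry 39 µM, and this reckoning omits it.

5. The forecast gives 1.8 (1.3 to 2.8) and 4 (2.3 to 12), higher than this reckoning, holding that “Ligand sequestration (39 µM in excess) pushes it above linear”.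

6. The flask gives 1.53 and 2.65.

    reagent + catalyst + left-handed substrate → catalyst + left-handed product (k = 25200 M⁻² min⁻¹)
    precatalyst → catalyst (k = 0.00249 min⁻¹)
    catalyst + added ligand ⇌ idle complex (K = 19600 M⁻¹, k = 48.5 M⁻¹ min⁻¹)
    reagent + catalyst + right-handed substrate → catalyst + right-handed product (k = 8650 M⁻² min⁻¹)

As load exponents, these results read 0.614 for doubling and 0.587 for the charge of 50 µM, against the 0.583 reckoned. The flask reaches 5.0% at 3.08 h, earlier than the release time of 6.69 h, a ratio of 0.460, which, put in place of the guessed u, gives an exponent of 0.577.

The readings come from a simulation from invented constants; scatter was added.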